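**Easy step.** Divide the target a flask has made by the catalyst charged and by the time, and you have a mean turnover rate.

| flask | starting material | coupling partner | free catalyst | remark | time |
|---|---|---|---|---|---|
| eta | 0.12 M | 0.11 M | 0.50 mM | run made earlier |  |
| beta | 0.22 M | 0.11 M | 0.50 mM | run made earlier |  |
| alpha | 0.10 M | 0.11 M | 0.59 mM | run made earlier |  |
| oak | 0.10 M | 0.400 M | 1.5 mM |  | 15 min |
| elm | 0.15 M | 0.0800 M | 0.80 mM |  | 15 min |
| maple | 0.10 M | 0.300 M | 0.25 mM |  | 15 min |
| cedar | 0.10 M | 0.110 M | 0.50 mM |  | 15 min |
| alder | 0.10 M | 0.110 M | 1.0 mM |  | 15 min |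

| run | time / min | target / % |
|---|---|---|
| eta | 0.500 | 1.5 |
| eta | 1.50 | 3.1 |
| eta | 3.00 | 8.2 |
| eta | 5.00 | 11.3 |
| eta | 6.00 | 13.5 |
| eta | 8.00 | 17.7 |
| eta | 10.0 | 19.9 |
| beta | 0.833 | 0 |
| beta | 1.33 | 0.9 |
| beta | 2.00 | 0.7 |
| beta | 3.00 | 4.1 |
| beta | 5.00 | 6.6 |
| beta | 6.00 | 6.0 |
| beta | 10.0 | 12.9 |
| alpha | 1.00 | 1.4 |
| alpha | 2.50 | 7.6 |
| alpha | 5.00 | 16.2 |
| alpha | 8.00 | 22.7 |
| alpha | 10.0 | 29.0 |

(each reading ± 1 percentage point)

- the analysis behind the earlier runs scatters by 1 percentage point, standard deviation
- a reading or a percentage of target counts all its forms, free or not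

1. all flasks from highest to lowest amount of target, in percent of the starting material charged, at 15 min (oak / elm / maple / cedar / alder)
2. the same order at 1.0 h (oak / elm / maple / cedar / alder)
3. the amount of target, in percent of the starting material charged of the flask you put first, at 15 min
4. the amount of target, in percent of the starting material charged of the flask you put last, at 15 min

**The rate.** Do this on the last alpha reading: 4.92 min⁻¹, the mean turnover rate, which is target made per catalyst charged per minute, with the curve replaced by its mean. Check what that costs. The straight line gives 14.5% at 5.00 min, alpha reads 16.2%, and the scatter is 1 percentage point. The eta and beta runs both charge 0.11 M of coupling partner, as does alpha, so its effect cannot be read from them.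

**Two extremes.** Multiply the rate by catalyst and time, divide by the starting material charged, and call this the reach. In the first extreme the rate holds until the starting material is gone, so the yield equals the reach, capped at 100%. In the second the rate falls in step with the starting material left, so the yield is one minus exp(−reach). Oak, where starting material is the limiting reagent, has a reach of 111%, which gives 100% or 67.0%. Maple has a reach of 18.4%, which gives 18.4% or 16.8%. Expect the first extreme, because the factor on target made from eta to beta at 10.0 min, 1.19, is smaller than the factor on starting material, 1.83. So I commit to oak close to the cap and maple close to 18.4%, with coupling partner unread in both.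

**The forecast.** It orders the flasks oak > alder > cedar > elm > maple at 15 min and oak > alder > cedar > maple > elm at 1.0 h, with oak at 72% and maple at 19%. It reads the bend in the curves thus: “This suggests target binds catalyst”. On maple we nearly agree, but on oak we differ.

**The result.** The flasks stand oak > alder > cedar > elm > maple at 15 min and oak > alder > cedar > maple > elm at 1.0 h.

    coupling partner + free catalyst → catalyst intermediate A (k = 3.10 M⁻¹ s⁻¹)
    catalyst intermediate A → catalyst intermediate B (k = 0.340 s⁻¹)
    starting material + catalyst intermediate B → catalyst intermediate C (k = 8.00 M⁻¹ s⁻¹)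
    catalyst intermediate C ⇌ free catalyst + target (K = 0.490 M, k = 0.250 s⁻¹)
    target + free catalyst ⇌ isomer of the product + free catalyst, rate k5*[free catalyst]*[target] forward; the back reaction follows from the equilibrium constant (K = 0.120, k = 0.210 M⁻¹ s⁻¹)
    coupling partner + target ⇌ idle adduct, settled at all times (K = 4.70 M⁻¹)

**The neighbour.** At 15 min oak holds 98.3% and maple 23.5%, above maple's reach of 18.4%. Repeat the division on maple: 6.27 min⁻¹, which is 1.27 times the alpha rate, at 0.300 M of coupling partner. Carry this rate to a neighbour with maple's recipe but 6.3 × 10⁻⁴ M of free catalyst. Its reach is 59.2%, and that flask gives 55.8%.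

Readings and results come from a simulation for an exercise.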